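Ring B of the target, with the C8 methyl stereocentre, C10 and the C5-bound gem-dimethyl carbon C4, is the carbon skeleton of (S)-pulegone. Ring A therefore lacks only C1–C3 and its sole functional group, the C1=C10 alkene. The route rests on disconnecting that alkene into two carbonyl groups. A titanium-mediated reductive coupling of a C10 ketone with a C1 aldehyde closes ring A and fixes the double-bond position in one operation. The precursor is a fully substituted cyclohexanone: quaternary C9 (methyl, allyl), C8 methyl, and a CMe2CH2CH2CHO chain at C5. The allyl group then serves as the handle for cross-metathesis, an Evans alkylation (C13), a Suzuki butenolide coupling and sulfation.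

Key step: step 5

Assumption: the target is taken as the free hydrogen sulfate exactly as drawn, so the pyridinium salt formed on sulfation is converted to the acid form by cold cation exchange.

Labels: terpenoid numbering is used. The decalin is C1–C10 (C4 gem-dimethyl, C5 and C10 ring fusion, C8 and C9 methyl-bearing). The side chain runs C11–C16 from C9, and C13 carries the CH2O carbon. Dec = (1S,2S,4aR)-1,2,5,5-tetramethyl-1,2,3,4,4a,5,6,7-octahydronaphthalen-1-yl.

Step 1
Reactants: 1 (S)-(−)-pulegone; 2 2-(2-bromoethyl)-1,3-dioxolane
Product: 5 (5S)-2-[4-(1,3-dioxolan-2-yl)-2-methylbutan-2-yl]-5-methylcyclohexan-1-one as C5 epimer mixture, via Grignard reagent 3 (not isolated), via magnesium enolate 4 (not isolated)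
Conditions: 2, Mg, THF, 20–30 °C; CuBr·SMe2 (10 mol %), −78 °C; 1, −78 → 0 °C; aq NH4Cl
Reagents that add atoms: 2-(2-bromoethyl)-1,3-dioxolane (2), BrCCC1OCCO1
Why: Copper-catalysed conjugate addition of a Grignard reagent to the s-cis-locked enone, a reaction type well established for pulegone, should form the C3–C4 bond and the quaternary gem-dimethyl carbon, while C8 is untouched and the unselective protonation at C5 is corrected in step 2.

Step 2
Reactants: 5 conjugate adduct (C5 epimer mixture); 6 iodomethane
Product: 9 (2R,3S,6R)-6-[4-(1,3-dioxolan-2-yl)-2-methylbutan-2-yl]-2,3-dimethylcyclohexan-1-one (all three ring substituents equatorial), via lithium enolate 7 (not isolated), via methylated stereoisomer mixture 8 (not isolated)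
Conditions: LiN(i-Pr)2 (1.05 equiv), THF, −78 °C; MeI, −78 → 0 °C; then NaOMe, MeOH, reflux in the same flask; chromatography
Reagents that add atoms: iodomethane (6), CI
Why: Kinetic enolate alkylation followed by base-mediated epimerisation: the hindered amide base removes a C9 methylene proton rather than the C5 methine proton next to the quaternary carbon, SN2 methylation follows, and methoxide then equilibrates both enolisable centres (C5 and C9) so that all stereoisomers should converge on the all-equatorial ketone, which sets C5 trans to the C8 methyl under thermodynamic control by the pulegone stereocentre.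

Step 3
Reactants: 9 all-equatorial 9-methyl ketone; 10 allyl bromide
Product: 12 (2S,3S,6R)-2-allyl-6-[4-(1,3-dioxolan-2-yl)-2-methylbutan-2-yl]-2,3-dimethylcyclohexan-1-one, via lithium enolate 11 (not isolated)
Conditions: LiN(i-Pr)2 (1.2 equiv), THF, −78 → 0 °C; DMPU, allyl bromide, −78 °C → rt
Reagents that add atoms: allyl bromide (10), C=CCBr
Why: Enolate C-alkylation: the axial C9–H is removed because a C5 enolate would force the tertiary alkyl group into the enolate plane, and half-chair enolate 11, holding the C5 and C8 substituents pseudo-equatorial, should accept allyl bromide along the stereoelectronically preferred axial trajectory on the face anti to the C5 side chain, which places allyl axial (cis to the C8 methyl) and the C9 methyl equatorial as the target requires.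

Step 4
Reactants: 12 allylated ketone acetal
Product: 13 4-[(1R,3S,4S)-3-allyl-3,4-dimethyl-2-oxocyclohexyl]-4-methylpentanal (ring B keto aldehyde)
Conditions: 1 M aq HCl, THF, rt; used without delay
Reagents that add atoms: water, O
Why: Acid-catalysed acetal hydrolysis should release the C1 aldehyde under conditions too mild for aldol closure or alkene migration, and C5 cannot drift because its equatorial orientation, anti to the axial allyl group, is by far the more stable one.

Step 5
Reactants: 13 ring B keto aldehyde
Product: 15 (1S,2S,4aR)-1-allyl-1,2,5,5-tetramethyl-1,2,3,4,4a,5,6,7-octahydronaphthalene (decalin core bearing the C9 allyl group), via titanium pinacolate 14 (not isolated)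
Conditions: TiCl3(DME)1.5, Zn–Cu couple, DME, reflux, 2 h; then 13 in DME by syringe pump over about 30 h, reflux, high dilution; filtration through Florisil
Reagents that add atoms: none
Why: Low-valent titanium, made in the flask by reducing TiCl3 with Zn–Cu, converts the aldehyde and the ketone into titanium-bound ketyl radicals, C–C bond formation between C1 and C10 gives pinacolate 14, and at reflux the strength of the Ti–O bonds drives extrusion of both oxygen atoms to leave the C1=C10 alkene. The closest known reaction type is the intramolecular McMurry coupling of keto aldehydes to cycloalkenes, which is dependable for six-membered rings and is known to deliver even heavily branched alkenes. Ring A closes by a formal 6-exo ketyl-to-carbonyl attack in which C1–C10 is the only new skeletal bond. No stereocentre is created and none is endangered, since C9 is quaternary, C8 is remote from any acidic site, and C5 already occupies its thermodynamically preferred orientation. The step needs control of the alkene position and chemoselectivity against intermolecular aldehyde coupling and against the allyl group: the first is built in because the double bond can only join the two former carbonyl carbons, the second is secured by slow addition at high dilution, and an isolated terminal alkene does not accept electrons from low-valent titanium.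

Step 6
Reactants: 16 (S)-4-benzyloxazolidin-2-one; 17 acryloyl chloride
Product: 18 (S)-3-acryloyl-4-benzyloxazolidin-2-one
Conditions: Et3N, LiCl, THF, −20 °C → rt
Reagents that add atoms: acryloyl chloride (17), C=CC(=O)Cl
Why: Lithium-chloride-assisted N-acylation of the oxazolidinone under amine base should avoid the strongly basic anions that polymerise acrylates and leaves the auxiliary stereocentre untouched.

Step 7
Reactants: 15 decalin core; 18 acryloyl imide
Product: 19 (4S)-4-benzyl-3-[(2E)-4-(Dec)but-2-enoyl]oxazolidin-2-one
Conditions: 18 (2 equiv), second-generation Hoveyda–Grubbs catalyst RuCl2(H2IMes)(=CH-C6H4-2-O-i-Pr) (5 mol %), CH2Cl2, 40 °C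
Reagents that add atoms: (S)-3-acryloyl-4-benzyloxazolidin-2-one (18), C=CC(=O)N1[C@@H](Cc2ccccc2)COC1=O
Why: Olefin cross-metathesis between a readily reacting terminal alkene and an electron-poor acryloyl imide that hardly homodimerises is inherently cross-selective and E-selective, installs C13 and the future CH2O carbon in one bond exchange, and should leave the hindered trisubstituted C1=C10 alkene unengaged by the ruthenium carbene.

Step 8
Reactants: 19 enoyl imide
Product: 20 (4S)-4-benzyl-3-[4-(Dec)butanoyl]oxazolidin-2-one
Conditions: H2 (1–4 atm), RhCl(PPh3)3 (10 mol %), toluene–EtOH, rt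
Reagents that add atoms: none
Why: Homogeneous hydrogenation with RhCl(PPh3)3 discriminates strongly by alkene substitution, so the 1,2-disubstituted enoyl double bond should be saturated while the trisubstituted ring alkene beside quaternary C9 is neither reduced nor isomerised.

Step 9
Reactants: 20 saturated imide; 21 allyl iodide
Product: 23 (4S)-4-benzyl-3-[(2R)-2-[2-(Dec)ethyl]pent-4-enoyl]oxazolidin-2-one, via sodium Z-enolate 22 (not isolated)
Conditions: NaN(SiMe3)2 (1.1 equiv), THF, −78 °C; allyl iodide (3 equiv), −78 → −45 °C
Reagents that add atoms: allyl iodide (21), C=CCI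
Why: Evans asymmetric alkylation: the chelated Z-enolate 22 is shielded on one face by the benzyl group of the (S)-auxiliary, so allyl iodide should enter from the opposite face and set C13 in the spatial arrangement of the target (the descriptor is R here and becomes S after step 11 only because the CIP priorities of the two chains change).

Step 10
Reactants: 23 allylated imide
Product: 24 (2R)-2-[2-(Dec)ethyl]pent-4-en-1-ol
Conditions: LiBH4, MeOH (1 equiv), Et2O, 0 °C; aq NaOH work-up
Reagents that add atoms: none
Why: Reductive cleavage of the N-acyloxazolidinone with LiBH4 attacks the exocyclic imide carbonyl, should give the primary alcohol without epimerising C13, touches neither alkene, and returns the auxiliary.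

Step 11
Reactants: 24 homoallylic-type alcohol; 25 4-bromofuran-2(5H)-one
Product: 27 4-[(4S)-4-(hydroxymethyl)-6-(Dec)hexyl]furan-2(5H)-one, via bis(9-BBN) borane 26 (not isolated)
Conditions: 9-BBN dimer (2.5 equiv B–H), THF, 0 °C → rt; then 3 M aq K3PO4, 25, PdCl2(dppf) (5 mol %), AsPh3 (5 mol %), DMF, rt
Reagents that add atoms: 4-bromofuran-2(5H)-one (25), O=C1C=C(Br)CO1
Why: 9-BBN hydroborates only the monosubstituted alkene with anti-Markovnikov regiochemistry (the free hydroxyl merely consumes one extra equivalent as a borinate that the aqueous base hydrolyses), and B-alkyl Suzuki–Miyaura coupling of 26 with the β-bromo enoate unit of 25 should form the C16–butenolide bond directly without touching C13 or the ring alkene.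

Step 12
Reactants: 27 butenolide alcohol; 28 sulfur trioxide–pyridine complex
Product: 30 (2S)-5-(5-oxo-2,5-dihydrofuran-3-yl)-2-[2-(Dec)ethyl]pentyl hydrogen sulfate (target CNP0360075.1), via pyridinium sulfate salt 29 (not isolated)
Conditions: SO3·pyridine (3 equiv), pyridine, 0 °C → rt; H2O; Dowex 50W (H+ form), MeOH–H2O, 0 °C; lyophilisation
Reagents that add atoms: sulfur trioxide–pyridine complex (28), [O-]S(=O)(=O)[n+]1ccccc1
Why: O-sulfation of the only hydroxyl group by an SO3–amine complex is a mild standard reaction that spares the butenolide and the alkene, and cold cation exchange should convert the pyridinium salt into the hydrogen sulfate without changing any stereocentre.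

Compound list
1 | (S)-(−)-pulegone | C[C@H]1CCC(=C(C)C)C(=O)C1 | starting material
2 | 2-(2-bromoethyl)-1,3-dioxolane | BrCCC1OCCO1 | starting material
3 | [2-(1,3-dioxolan-2-yl)ethyl]magnesium bromide | Br[Mg]CCC1OCCO1 | intermediate
4 | bromomagnesium C5=C10 enolate of the conjugate adduct | C[C@H]1CCC(C(C)(C)CCC2OCCO2)=C(O[Mg]Br)C1 | intermediate
5 | (5S)-2-[4-(1,3-dioxolan-2-yl)-2-methylbutan-2-yl]-5-methylcyclohexan-1-one, C5 epimer mixture | C[C@H]1CCC(C(C)(C)CCC2OCCO2)C(=O)C1 | intermediate
6 | iodomethane | CI | starting material
7 | lithium C9=C10 enolate of 5 | C[C@H]1CCC(C(C)(C)CCC2OCCO2)C(O[Li])=C1 | intermediate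
8 | 9-methyl ketone, mixture of C5 and C9 stereoisomers | C[C@H]1CCC(C(C)(C)CCC2OCCO2)C(=O)C1C | intermediate
9 | (2R,3S,6R)-6-[4-(1,3-dioxolan-2-yl)-2-methylbutan-2-yl]-2,3-dimethylcyclohexan-1-one | C[C@H]1CC[C@H](C(C)(C)CCC2OCCO2)C(=O)[C@@H]1C | intermediate
10 | allyl bromide | C=CCBr | starting material
11 | lithium C9=C10 enolate of 9 (tetrasubstituted) | C[C@H]1CC[C@H](C(C)(C)CCC2OCCO2)C(O[Li])=C1C | intermediate
12 | (2S,3S,6R)-2-allyl-6-[4-(1,3-dioxolan-2-yl)-2-methylbutan-2-yl]-2,3-dimethylcyclohexan-1-one | C[C@H]1CC[C@H](C(C)(C)CCC2OCCO2)C(=O)[C@@]1(C)CC=C | intermediate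
13 | 4-[(1R,3S,4S)-3-allyl-3,4-dimethyl-2-oxocyclohexyl]-4-methylpentanal | C[C@H]1CC[C@H](C(C)(C)CCC=O)C(=O)[C@@]1(C)CC=C | intermediate
14 | titanium pinacolate (cyclic C1,C10-diolate on titanium, drawn in its simplest form; C1 and C10 unspecified) | C[C@H]1CC[C@H]2C3(O[Ti]OC3CCC2(C)C)[C@@]1(C)CC=C | intermediate
15 | (1S,2S,4aR)-1-allyl-1,2,5,5-tetramethyl-1,2,3,4,4a,5,6,7-octahydronaphthalene | C[C@H]1CC[C@H]2C(=CCCC2(C)C)[C@@]1(C)CC=C | intermediate
16 | (S)-4-benzyloxazolidin-2-one | O=C1N[C@@H](Cc2ccccc2)CO1 | starting material
17 | acryloyl chloride | C=CC(=O)Cl | starting material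
18 | (S)-3-acryloyl-4-benzyloxazolidin-2-one | C=CC(=O)N1[C@@H](Cc2ccccc2)COC1=O | intermediate
19 | (4S)-4-benzyl-3-[(2E)-4-(Dec)but-2-enoyl]oxazolidin-2-one | C[C@H]1CC[C@H]2C(=CCCC2(C)C)[C@@]1(C)C/C=C/C(=O)N1[C@@H](Cc2ccccc2)COC1=O | intermediate
20 | (4S)-4-benzyl-3-[4-(Dec)butanoyl]oxazolidin-2-one | C[C@H]1CC[C@H]2C(=CCCC2(C)C)[C@@]1(C)CCCC(=O)N1[C@@H](Cc2ccccc2)COC1=O | intermediate
21 | allyl iodide | C=CCI | starting material
22 | sodium Z-enolate of 20 | C[C@H]1CC[C@H]2C(=CCCC2(C)C)[C@@]1(C)CC/C=C(\O[Na])N1[C@@H](Cc2ccccc2)COC1=O | intermediate
23 | (4S)-4-benzyl-3-[(2R)-2-[2-(Dec)ethyl]pent-4-enoyl]oxazolidin-2-one | C[C@H]1CC[C@H]2C(=CCCC2(C)C)[C@@]1(C)CC[C@H](CC=C)C(=O)N1[C@@H](Cc2ccccc2)COC1=O | intermediate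
24 | (2R)-2-[2-(Dec)ethyl]pent-4-en-1-ol | C[C@H]1CC[C@H]2C(=CCCC2(C)C)[C@@]1(C)CC[C@H](CC=C)CO | intermediate
25 | 4-bromofuran-2(5H)-one | O=C1C=C(Br)CO1 | starting material
26 | C16 B-alkyl-9-BBN carrying an O-(9-BBN) borinate on the C13 CH2O group | C[C@H]1CC[C@H]2C(=CCCC2(C)C)[C@@]1(C)CC[C@H](CCCB1C2CCCC1CCC2)COB1C2CCCC1CCC2 | intermediate
27 | 4-[(4S)-4-(hydroxymethyl)-6-(Dec)hexyl]furan-2(5H)-one | C[C@H]1CC[C@H]2C(=CCCC2(C)C)[C@@]1(C)CC[C@H](CCCC1=CC(=O)OC1)CO | intermediate
28 | sulfur trioxide–pyridine complex | [O-]S(=O)(=O)[n+]1ccccc1 | starting material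
29 | pyridinium salt of the target sulfate | C[C@H]1CC[C@H]2C(=CCCC2(C)C)[C@@]1(C)CC[C@H](CCCC1=CC(=O)OC1)COS(=O)(=O)[O-].c1cc[nH+]cc1 | intermediate
30 | (2S)-5-(5-oxo-2,5-dihydrofuran-3-yl)-2-[2-(Dec)ethyl]pentyl hydrogen sulfate | C[C@H]1CC[C@H]2C(=CCCC2(C)C)[C@@]1(C)CC[C@H](CCCC1=CC(=O)OC1)COS(=O)(=O)O | target

Total step count: 12. Longest linear sequence: 11 (steps 1–5 and 7–12, from (S)-pulegone); step 6 is a one-step side branch.

Steps most likely to fail

Step 5 (ring A closure). The congested C10 ketone may stay inert or be simply reduced while aldehyde units couple between molecules. The reaction may also stall at the pinacolate stage, or Lewis-acidic titanium residues may shift the new double bond toward C5. The fallback sets out from 13 and comes back at 15, keeping the C1–C10 bond but splitting coupling and deoxygenation into separate, stereospecific operations. SmI2 with t-BuOH in THF (−78 °C → rt) should effect a ketyl–carbonyl pinacol cyclisation in which chelation of both oxygens to samarium favours the cis-diol 8-allyl-4,4,7,8-tetramethyldecahydronaphthalene-1,8a-diol F1. Thiocarbonyldiimidazole and DMAP in refluxing toluene should convert it into the cyclic thionocarbonate F2. Corey–Winter syn-elimination with P(OMe)3 at reflux then extrudes the bridging unit and gives 15, with the alkene again confined to C1=C10.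

Step 3 (quaternary C9). Facial selectivity of the allylation may be poor, enolisation may leak toward C5, or O-allylation may compete. The fallback sets out from 9 and comes back at 12, replacing substrate control by catalyst control. The enolate of 9 is trapped on oxygen with allyl chloroformate (LiN(i-Pr)2, TMEDA, THF, −78 °C) to give the allyl enol carbonate F3, which can be purified as the single C9=C10 regioisomer. Decarboxylative allylic alkylation of the Tsuji type follows, with Pd2(dba)3 and (R)-t-Bu-PHOX in toluene at 25 °C. This is the ligand enantiomer that delivers allyl to the corresponding face in the parent 2-methylcyclohexanone series. It regenerates the enolate site-specifically and should reinforce delivery of allyl to the required face, giving 12.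

Step 11 (butenolide coupling). The bromobutenolide may degrade in aqueous base, the free hydroxyl may add to it by addition–elimination, or transmetalation may be slow. The fallback sets out from 24 (through borane 26) and comes back at 27, using a base-insensitive heteroaryl partner that is oxidised afterwards. Suzuki–Miyaura coupling of 26 with 3-bromofuran (PdCl2(dppf), aq K3PO4, DMF–THF, 50 °C) should give the furan alcohol (2S)-5-(furan-3-yl)-2-[2-(Dec)ethyl]pentan-1-ol F4. Dye-sensitised photooxygenation (O2, rose bengal, i-Pr2NEt, CH2Cl2, −78 °C, visible light) exploits the much faster [4+2] addition of singlet oxygen to the furan than its ene reaction with the ring alkene. The hindered base removes the less hindered endoperoxide proton, which should give the γ-hydroxybutenolide F5 with the carbonyl distal to the chain. NaBH4 in EtOH at 0 °C followed by dilute acid reduces the masked aldehyde and relactonises to 27.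

Further compounds
F1 | step 5 | 8-allyl-4,4,7,8-tetramethyldecahydronaphthalene-1,8a-diol, cis-diol (C1 and C10 configuration left open, both are erased on elimination) | C[C@H]1CC[C@H]2C(O)(C(O)CCC2(C)C)[C@@]1(C)CC=C
F2 | step 5 | cyclic C1,C10-thionocarbonate of F1 | C[C@H]1CC[C@H]2C3(OC(=S)OC3CCC2(C)C)[C@@]1(C)CC=C
F3 | step 3 | allyl enol carbonate of 9 (C9=C10 enol) | C[C@H]1CC[C@H](C(C)(C)CCC2OCCO2)C(OC(=O)OCC=C)=C1C
F4 | step 11 | (2S)-5-(furan-3-yl)-2-[2-(Dec)ethyl]pentan-1-ol | C[C@H]1CC[C@H]2C(=CCCC2(C)C)[C@@]1(C)CC[C@H](CCCc1ccoc1)CO
F5 | step 11 | 5-hydroxy-4-[(4S)-4-(hydroxymethyl)-6-(Dec)hexyl]furan-2(5H)-one (hemiacetal carbon unspecified) | C[C@H]1CC[C@H]2C(=CCCC2(C)C)[C@@]1(C)CC[C@H](CCCC1=CC(=O)OC1O)CO
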